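**Target.** Compound 18 is (3R)-3-[2-hydroxy-4-methoxy-3-(3-methylbut-2-en-1-yl)phenyl]-5-methoxy-3,4-dihydro-2H-chromen-7-ol. The descriptor R follows from the stereo-SMILES: at C3 the priorities are C2 > C1' > C4 > H. The route runs from compound 1 to compound 18 in 14 steps, with the carbenoid C–H insertion as step 11.

## The problem

The target 18 is an isoflavan: a chroman (ring A fused to the oxygen heterocycle, ring C) that carries ring B at C3. Ring A is a phloroglucinol unit whose three oxygens are differentiated as O1 of ring C, a C5 methoxy group and a free C7 hydroxyl. Ring B is 1,2,3,4-tetrasubstituted, with the prenyl group wedged between the 2'-hydroxyl and the 4'-methoxy group. C3 is the only stereocentre and nothing else in the molecule can relay chirality to it, so a reagent or catalyst has to set it. It is secure in the isoflavan itself, but in any precursor with a carbonyl group at C4 it is both benzylic and alpha to the carbonyl and therefore labile to base. The prenyl alkene rules out hydrogenation and hydrogenolysis, and under protic acid it cyclises onto a free 2'-hydroxyl, so acid-labile protecting groups on that oxygen are a liability. The two electron-rich phenols must stay masked until the end, and the three oxygen donors of ring A make any leaving group at C4 ionise very easily. The enabling feature is that the O1–C2 bond of ring C is an aryl alkyl ether of the same kind as the C5–OCH3 bond on the other side of C4a. Ring A can therefore enter as a symmetric 2,6-dimethoxy-4-oxyphenyl unit: one methoxy carbon is turned into C2 by C–H insertion of a carbene centred on C3, and the other stays as the C5 methoxy group.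

## Retrosynthesis

**Unmasking (18 from 17).** The two O–Si bonds are cut last. Silyl ethers are chosen for both phenols because the 2'-oxygen must carry a group with no C–H bond alpha to oxygen (an O-alkyl or acetal group there would be attacked by the carbene of the key step) and must be freed without acid because of the neighbouring prenyl group. Buffered fluoride meets both demands and leaves C3 alone.

**Removal of the C4 oxygen (17 from 16 from 15).** The two C4–H bonds are traced back to a C4 ketone. The carbonyl is not a detour: it makes C3 a usable carbene centre (acceptor group, no 1,2-hydrogen shift possible, acidified CH2 for diazo transfer). It is removed in two operations, a non-basic hydride reduction to alcohol 16 and an ionic hydrogenation that exploits the donor power of ring A. Hydrogenolysis is excluded by the prenyl group. A xanthate and tin hydride sequence would cost one more step and would need an alkoxide next to two aryl silyl ethers. The forward steps must never expose ketone 15 to base and must trap the C4 cation with hydride before it can lose the C3 proton.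

**Key disconnection (15 from 14).** The C2–C3 bond is cut, which opens ring C and removes the stereocentre in one stroke, leaving the acyclic, achiral diazoketone 14 with a symmetric ring A. The neighbouring cuts are less attractive. Cutting O1–C2 or O1–C8a needs a ring A whose three oxygens are already differentiated and sets C3 in a separate operation. Cutting C3–C1' would create the stereocentre by enolate arylation, that is, under the basic conditions in which it racemises. The forward reaction must favour insertion into a methoxy C–H bond over attack on the methoxy oxygen, and a chiral catalyst must control the configuration at C3.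

**Diazo group (14 from 13).** The C=N2 unit is cut back to the methylene group of deoxybenzoin 13, which is flanked by the ketone and ring B and is acidic enough for direct sulfonyl azide transfer.

**Union of the halves (13 from 12 from 11 and 8).** The C4–C4a bond is cut between an aryl anion and an aldehyde; alcohol 12 is then oxidised. The symmetry of ring A is used again here: the position between the two methoxy groups of 10 is the one that lithiates, giving 11. Friedel–Crafts acylation would be directed ortho to the third oxygen and needs Lewis acids that the prenyl group would not survive. A cut at C3–C4 would need a ring B benzylic anion next to a silyloxy group, which invites silyl migration. The two fragments are of similar size.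

**Ring A fragment (11 from 10 from 9).** One silylation of 3,5-dimethoxyphenol (9) and one lithiation; no oxygen has to be differentiated.

**Homologation of ring B (8 from 7 from 6).** The aldehyde carbon of 8 becomes C4 and is added to benzaldehyde 6 by methoxymethylenation (enol ether 7) and hydrolysis, two routine steps that leave the prenyl and silyl groups untouched.

**Prenyl group (6 from 5 from 4 from 3 from 1 and 2).** The C3'–CH2 bond is cut by an aromatic Claisen transform to the 1,1-dimethylallyl ether 4. Ether 4 comes from the propargyl ether 3 by semihydrogenation, and 3 comes from 2-hydroxy-4-methoxybenzaldehyde (1) and the propargylic chloride 2. Direct C-prenylation of 1 would give mixtures of O- and C-alkylation and of ring positions. The sigmatropic route can deliver the group only to the single free ortho position, between the two oxygens. Silylation of 5 then gives 6.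

## Roads not taken

**Alternative 1: quinone methide and ammonium enolate annulation.** Here C3–C4 and the O1–C2 acyl bond are cut. Base releases an ortho-quinone methide from sulfone A1. A benzotetramisole-bound enolate, made from arylacetic acid A2 and pivaloyl chloride, adds to it at C4 and then lactonises to the (3R)-dihydrocoumarin A3.
- Merits: isothiourea catalysis of this formal [4+2] annulation is an established reaction type, and C4 arrives as CH2, so no oxygen has to be removed there. In both respects this road is better than the chosen one.
- Weak points: the quinone methide has no substituent on its methide carbon and is therefore prone to self-reaction. The stereocentre of A3 is alpha to an aryl ester and is made under base. A1 needs a ring A with three differentiated oxygens plus a benzylic sulfone. A2 needs one more oxidation level than aldehyde 8. The lactone must still be reduced and the ring reclosed by Mitsunobu etherification. The acetal on the 2'-oxygen would have to be removed with acid next to the prenyl group.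
- Comparison: the chosen plan offers a ring A made in one step from 9 and a ring C whose C2 is already in the molecule.

**Alternative 2: one-carbon ring expansion of a benzofuran.** Here C2–C3 and C3–C4 are cut together. The arylchlorocarbene from diazirine A5 adds to the furan double bond of benzofuran A4, and the adduct opens with loss of chloride to the 3-arylbenzopyrylium chloride A6.
- Merits: two ring bonds form in one convergent step from flat, robust partners, more skeleton per step than the chosen insertion.
- Weak points: A6 is achiral, so C3 has to be set afterwards by an asymmetric reduction of the heterocycle. That reduction is incompatible with a prenyl alkene, which is why ring B carries bromine and the prenyl group would be coupled late at a hindered position, with the usual risk of allyl transposition. The carbon-insertion step itself is young chemistry for oxygen heterocycles.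
- Comparison: the chosen plan forms only one bond in its key step, but sets C3 in the same step and carries the prenyl group through from the start.

**Alternative 3: desymmetrising aryl ether closure.** Here O1–C8a is cut. CuI and a chiral diamine couple one of the two enantiotopic hydroxymethyl oxygens of diol A7 with the aryl bromide carbon to give chroman A8, whose C3 is quaternary.
- Merits: copper-catalysed desymmetrisation of such diols has close precedent, the quaternary centre cannot epimerise, and no oxygen ever sits at C4. On stereochemical security this road is the safest of all.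
- Weak points: the spare hydroxymethyl arm has to be removed by oxidation and decarbonylation with stoichiometric RhCl(PPh3)3 at a hindered neopentyl position, under heat and next to an alkene that rhodium hydrides can isomerise. A7 needs a brominated, fully differentiated ring A benzyl unit and a ring B malonate. The acetal groups again call for acid at the end.
- Comparison: the chosen plan builds no atom that must later be excised and reaches the target in fewer steps. It pays with a stereocentre that has to be guarded through two steps.

Key step: step 11

Assumption: the sense of induction of Rh2(S-PTTL)4 in this new substrate class is not known. The (S)-ligand series is written, and the mirror-image catalyst Rh2(R-PTTL)4 would be used if the insertion turns out to favour the (3S) series.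

## Route

Step 1
Reactants: 1 2-hydroxy-4-methoxybenzaldehyde; 2 3-chloro-3-methylbut-1-yne
Product: 3 4-methoxy-2-[(2-methylbut-3-yn-2-yl)oxy]benzaldehyde
Conditions: DBU, CuCl2·2H2O (cat.), MeCN, 0 °C
Reagents that add atoms: none
Why: Copper-catalysed O-propargylation of a phenol with a tertiary propargylic chloride, the standard entry to aryl 1,1-dimethylpropargyl ethers; the mild base and low temperature leave the aldehyde alone.

Step 2
Reactants: 3 4-methoxy-2-[(2-methylbut-3-yn-2-yl)oxy]benzaldehyde
Product: 4 4-methoxy-2-[(2-methylbut-3-en-2-yl)oxy]benzaldehyde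
Conditions: H2 (1 atm), Pd/CaCO3 poisoned with Pb(OAc)2, quinoline, EtOAc, rt
Reagents that add atoms: none
Why: Lindlar semihydrogenation of the terminal alkyne; the poisoned catalyst should stop at the alkene and not touch the aldehyde or the aryl ether.

Step 3
Reactants: 4 4-methoxy-2-[(2-methylbut-3-en-2-yl)oxy]benzaldehyde
Product: 5 2-hydroxy-4-methoxy-3-(3-methylbut-2-en-1-yl)benzaldehyde
Conditions: PhNEt2, 120 °C
Reagents that add atoms: none
Why: Aromatic Claisen rearrangement; the [3,3] shift inverts the allyl unit so that the tertiary ether becomes a prenyl group, delivered to the only free ortho position (between the two oxygens), and enolisation restores the phenol.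

Step 4
Reactants: 5 2-hydroxy-4-methoxy-3-(3-methylbut-2-en-1-yl)benzaldehyde
Product: 6 2-[(tert-butyldimethylsilyl)oxy]-4-methoxy-3-(3-methylbut-2-en-1-yl)benzaldehyde
Conditions: TBSOTf, 2,6-lutidine, CH2Cl2, 0 °C
Reagents that add atoms: tert-butyldimethylsilyl trifluoromethanesulfonate, CC(C)(C)[Si](C)(C)OS(=O)(=O)C(F)(F)F
Why: Silylation of a hindered, hydrogen-bonded phenol with the silyl triflate; the silyl ether has no C–H bond alpha to oxygen and is later removed by fluoride without acid.

Step 5
Reactants: 6 2-[(tert-butyldimethylsilyl)oxy]-4-methoxy-3-(3-methylbut-2-en-1-yl)benzaldehyde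
Product: 7 tert-butyl[3-methoxy-6-(2-methoxyethenyl)-2-(3-methylbut-2-en-1-yl)phenoxy]dimethylsilane (E/Z mixture)
Conditions: Ph3P(CH2OMe)Cl, KOtBu, THF, 0 °C; then 6, 0 °C to rt
Reagents that add atoms: (methoxymethyl)triphenylphosphonium chloride, COC[P+](c1ccccc1)(c1ccccc1)c1ccccc1.[Cl-]
Why: Wittig methoxymethylenation of an aromatic aldehyde; the ylide is preformed with a slight deficit of base so that no alkoxide is left to attack the aryl silyl ether, and the alkene geometry is irrelevant.

Step 6
Reactants: 7 tert-butyl[3-methoxy-6-(2-methoxyethenyl)-2-(3-methylbut-2-en-1-yl)phenoxy]dimethylsilane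
Product: 8 2-{2-[(tert-butyldimethylsilyl)oxy]-4-methoxy-3-(3-methylbut-2-en-1-yl)phenyl}acetaldehyde
Conditions: HCO2H, H2O (2 equiv), CH2Cl2, 0 °C to rt; crude product used at once
Reagents that add atoms: water, O
Why: Acid hydrolysis of an enol ether; the enol ether is far more basic than the trisubstituted prenyl alkene, so a weak acid should unmask the aldehyde selectively, and the aryl silyl ether tolerates it.

Step 7
Reactants: 9 3,5-dimethoxyphenol
Product: 10 (3,5-dimethoxyphenoxy)tri(propan-2-yl)silane
Conditions: TIPSCl, imidazole, DMF, rt
Reagents that add atoms: chlorotri(propan-2-yl)silane, CC(C)[Si](Cl)(C(C)C)C(C)C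
Why: Standard silylation of a phenol; the bulky silyl group resists butyllithium and shields its own ortho positions from metalation.

Step 8
Reactants: 10 (3,5-dimethoxyphenoxy)tri(propan-2-yl)silane; 8 2-{2-[(tert-butyldimethylsilyl)oxy]-4-methoxy-3-(3-methylbut-2-en-1-yl)phenyl}acetaldehyde
Product: 12 rac-2-{2-[(tert-butyldimethylsilyl)oxy]-4-methoxy-3-(3-methylbut-2-en-1-yl)phenyl}-1-{2,6-dimethoxy-4-[(triisopropylsilyl)oxy]phenyl}ethan-1-ol, via aryllithium 11 (not isolated)
Conditions: n-BuLi, THF, 0 °C to rt; then 8, −78 °C; H2O quench
Reagents that add atoms: none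
Why: Directed ortho-lithiation at the position flanked by both methoxy groups, then 1,2-addition of the aryllithium to the aldehyde at low temperature; the aryllithium is used in excess, and the new carbinol centre is not controlled because the next step removes it.

Step 9
Reactants: 12 rac-2-{2-[(tert-butyldimethylsilyl)oxy]-4-methoxy-3-(3-methylbut-2-en-1-yl)phenyl}-1-{2,6-dimethoxy-4-[(triisopropylsilyl)oxy]phenyl}ethan-1-ol
Product: 13 2-{2-[(tert-butyldimethylsilyl)oxy]-4-methoxy-3-(3-methylbut-2-en-1-yl)phenyl}-1-{2,6-dimethoxy-4-[(triisopropylsilyl)oxy]phenyl}ethan-1-one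
Conditions: Dess–Martin periodinane, pyridine, CH2Cl2, 0 °C to rt
Reagents that add atoms: none
Why: Dess–Martin oxidation of a secondary benzylic alcohol; the pyridine buffer protects the electron-rich, acid-sensitive carbinol from dehydration, and the alkene and silyl ethers are inert.

Step 10
Reactants: 13 2-{2-[(tert-butyldimethylsilyl)oxy]-4-methoxy-3-(3-methylbut-2-en-1-yl)phenyl}-1-{2,6-dimethoxy-4-[(triisopropylsilyl)oxy]phenyl}ethan-1-one
Product: 14 2-{2-[(tert-butyldimethylsilyl)oxy]-4-methoxy-3-(3-methylbut-2-en-1-yl)phenyl}-2-diazo-1-{2,6-dimethoxy-4-[(triisopropylsilyl)oxy]phenyl}ethan-1-one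
Conditions: 4-acetamidobenzenesulfonyl azide, DBU, dry MeCN, 0 °C to rt
Reagents that add atoms: 4-acetamidobenzenesulfonyl azide, CC(=O)Nc1ccc(cc1)S(=O)(=O)N=[N+]=[N-]
Why: Regitz diazo transfer to a deoxybenzoin, whose methylene group is activated by both the ketone and ring B; dry conditions keep the amidine base from cleaving the aryl silyl ethers.

Step 11
Reactants: 14 2-{2-[(tert-butyldimethylsilyl)oxy]-4-methoxy-3-(3-methylbut-2-en-1-yl)phenyl}-2-diazo-1-{2,6-dimethoxy-4-[(triisopropylsilyl)oxy]phenyl}ethan-1-one
Product: 15 (3R)-3-{2-[(tert-butyldimethylsilyl)oxy]-4-methoxy-3-(3-methylbut-2-en-1-yl)phenyl}-5-methoxy-7-[(triisopropylsilyl)oxy]-2,3-dihydro-4H-chromen-4-one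
Conditions: Rh2(S-PTTL)4 (dirhodium tetrakis[N-phthaloyl-(S)-tert-leucinate], 2 mol %), PhCF3, 4 Å MS, 0 °C to rt, slow addition of 14
Reagents that add atoms: none
Why: Proposed new method: the divalent rhodium dimer should expel N2 from 14 to give an aryl/acyl carbenoid at C3, which inserts into a C–H bond of an ortho methoxy group through a concerted, hydride-transfer-like transition state and so forms C2–C3; the closest known reaction types are the dirhodium tetracarboxylate-catalysed insertion of ortho-alkoxyaryl diazoketones into O–CH2R bonds to give chroman-4-ones and the intermolecular insertion of aryl/acceptor carbenoids into methyl ether C–H bonds, whereas an intramolecular insertion into O–CH3 with an aryl group on the carbenoid carbon has not been shown. Ring C closes as a six-membered ring made of C3, C4, C4a, the ipso carbon that becomes C8a, O1 and the methoxy carbon that becomes C2, the only ring size open to C–H insertion on ring A because the fifth atom of the tether is oxygen. C3 is the only new stereocentre and 14 contains none, so its configuration is set by the chiral carboxylate ligands, which decide the face of the carbenoid that the C–H bond approaches. The two methoxy groups are equivalent by the symmetry of ring A, so there is no regiochemical choice and the one left over becomes the C5 methoxy group. The step needs C–H insertion to win over attack of the methoxy oxygen on the carbenoid: an aryl ether oxygen is a weak donor, ylide formation at a metal carbenoid is reversible, and methyl is the poorest migrating group for the 1,2-shift that would follow, so in a non-nucleophilic solvent the ylide should revert and the hydridic O–CH3 bond should be consumed by insertion. On ring B the 2'-silyl ether has no C–H bond alpha to oxygen and its silicon-bound methyl groups are not activated, while the prenyl alkene sits meta to the carbenoid-bearing carbon and cannot be reached within the molecule; slow addition holds back carbene dimerisation and intermolecular cyclopropanation. Product 15 is kept away from base and taken on promptly because its C3–H bond is acidic.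

Step 12
Reactants: 15 (3R)-3-{2-[(tert-butyldimethylsilyl)oxy]-4-methoxy-3-(3-methylbut-2-en-1-yl)phenyl}-5-methoxy-7-[(triisopropylsilyl)oxy]-2,3-dihydro-4H-chromen-4-one
Product: 16 (3R)-3-{2-[(tert-butyldimethylsilyl)oxy]-4-methoxy-3-(3-methylbut-2-en-1-yl)phenyl}-5-methoxy-7-[(triisopropylsilyl)oxy]-3,4-dihydro-2H-chromen-4-ol (mixture of C4 epimers)
Conditions: iBu2AlH, CH2Cl2, −78 °C; MeOH, then aq KNaC4H4O6
Reagents that add atoms: none
Why: Carbonyl reduction with a Lewis acidic, non-basic aluminium hydride at low temperature, which should deliver hydride faster than C3 can enolise; the C4 configuration does not matter because this centre becomes CH2 in the next step.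

Step 13
Reactants: 16 (3R)-3-{2-[(tert-butyldimethylsilyl)oxy]-4-methoxy-3-(3-methylbut-2-en-1-yl)phenyl}-5-methoxy-7-[(triisopropylsilyl)oxy]-3,4-dihydro-2H-chromen-4-ol
Product: 17 (3R)-3-{2-[(tert-butyldimethylsilyl)oxy]-4-methoxy-3-(3-methylbut-2-en-1-yl)phenyl}-5-methoxy-7-[(triisopropylsilyl)oxy]-3,4-dihydro-2H-chromene
Conditions: Et3SiH (10 equiv), CF3CO2H (3 equiv), CH2Cl2, −78 to −40 °C
Reagents that add atoms: none
Why: Ionic hydrogenation of a benzylic alcohol; the three oxygen donors of ring A let C4 ionise at low temperature, where the prenyl alkene is not protonated, and a large excess of silane should trap the cation before it can lose the C3 proton, so C3 is carried through unchanged.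

Step 14
Reactants: 17 (3R)-3-{2-[(tert-butyldimethylsilyl)oxy]-4-methoxy-3-(3-methylbut-2-en-1-yl)phenyl}-5-methoxy-7-[(triisopropylsilyl)oxy]-3,4-dihydro-2H-chromene
Product: 18 (3R)-3-[2-hydroxy-4-methoxy-3-(3-methylbut-2-en-1-yl)phenyl]-5-methoxy-3,4-dihydro-2H-chromen-7-ol
Conditions: Bu4NF, AcOH, THF, 0 °C to rt
Reagents that add atoms: none
Why: Fluoride cleavage of both aryl silyl ethers; the acetic acid buffer keeps the liberated electron-rich phenols from standing as phenoxides, and no acid strong enough to cyclise the prenyl group onto the 2'-hydroxyl is present.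

## Compound list

1 | 2-hydroxy-4-methoxybenzaldehyde | COc1ccc(C=O)c(O)c1 | starting material
2 | 3-chloro-3-methylbut-1-yne | CC(C)(Cl)C#C | starting material
3 | 4-methoxy-2-[(2-methylbut-3-yn-2-yl)oxy]benzaldehyde | COc1ccc(C=O)c(OC(C)(C)C#C)c1 | intermediate
4 | 4-methoxy-2-[(2-methylbut-3-en-2-yl)oxy]benzaldehyde | COc1ccc(C=O)c(OC(C)(C)C=C)c1 | intermediate
5 | 2-hydroxy-4-methoxy-3-(3-methylbut-2-en-1-yl)benzaldehyde | COc1ccc(C=O)c(O)c1CC=C(C)C | intermediate
6 | 2-[(tert-butyldimethylsilyl)oxy]-4-methoxy-3-(3-methylbut-2-en-1-yl)benzaldehyde | COc1ccc(C=O)c(O[Si](C)(C)C(C)(C)C)c1CC=C(C)C | intermediate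
7 | tert-butyl[3-methoxy-6-(2-methoxyethenyl)-2-(3-methylbut-2-en-1-yl)phenoxy]dimethylsilane (E/Z mixture) | COC=Cc1ccc(OC)c(CC=C(C)C)c1O[Si](C)(C)C(C)(C)C | intermediate
8 | 2-{2-[(tert-butyldimethylsilyl)oxy]-4-methoxy-3-(3-methylbut-2-en-1-yl)phenyl}acetaldehyde | O=CCc1ccc(OC)c(CC=C(C)C)c1O[Si](C)(C)C(C)(C)C | intermediate
9 | 3,5-dimethoxyphenol | COc1cc(O)cc(OC)c1 | starting material
10 | (3,5-dimethoxyphenoxy)tri(propan-2-yl)silane | COc1cc(O[Si](C(C)C)(C(C)C)C(C)C)cc(OC)c1 | intermediate
11 | {2,6-dimethoxy-4-[(triisopropylsilyl)oxy]phenyl}lithium | [Li]c1c(OC)cc(O[Si](C(C)C)(C(C)C)C(C)C)cc1OC | intermediate (not isolated)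
12 | rac-2-{2-[(tert-butyldimethylsilyl)oxy]-4-methoxy-3-(3-methylbut-2-en-1-yl)phenyl}-1-{2,6-dimethoxy-4-[(triisopropylsilyl)oxy]phenyl}ethan-1-ol | COc1cc(O[Si](C(C)C)(C(C)C)C(C)C)cc(OC)c1C(O)Cc1ccc(OC)c(CC=C(C)C)c1O[Si](C)(C)C(C)(C)C | intermediate
13 | 2-{2-[(tert-butyldimethylsilyl)oxy]-4-methoxy-3-(3-methylbut-2-en-1-yl)phenyl}-1-{2,6-dimethoxy-4-[(triisopropylsilyl)oxy]phenyl}ethan-1-one | COc1cc(O[Si](C(C)C)(C(C)C)C(C)C)cc(OC)c1C(=O)Cc1ccc(OC)c(CC=C(C)C)c1O[Si](C)(C)C(C)(C)C | intermediate
14 | 2-{2-[(tert-butyldimethylsilyl)oxy]-4-methoxy-3-(3-methylbut-2-en-1-yl)phenyl}-2-diazo-1-{2,6-dimethoxy-4-[(triisopropylsilyl)oxy]phenyl}ethan-1-one | COc1cc(O[Si](C(C)C)(C(C)C)C(C)C)cc(OC)c1C(=O)C(=[N+]=[N-])c1ccc(OC)c(CC=C(C)C)c1O[Si](C)(C)C(C)(C)C | intermediate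
15 | (3R)-3-{2-[(tert-butyldimethylsilyl)oxy]-4-methoxy-3-(3-methylbut-2-en-1-yl)phenyl}-5-methoxy-7-[(triisopropylsilyl)oxy]-2,3-dihydro-4H-chromen-4-one | COc1cc(O[Si](C(C)C)(C(C)C)C(C)C)cc2c1C(=O)[C@H](c1ccc(OC)c(CC=C(C)C)c1O[Si](C)(C)C(C)(C)C)CO2 | intermediate
16 | (3R)-3-{2-[(tert-butyldimethylsilyl)oxy]-4-methoxy-3-(3-methylbut-2-en-1-yl)phenyl}-5-methoxy-7-[(triisopropylsilyl)oxy]-3,4-dihydro-2H-chromen-4-ol (C4 epimers) | COc1cc(O[Si](C(C)C)(C(C)C)C(C)C)cc2c1C(O)[C@H](c1ccc(OC)c(CC=C(C)C)c1O[Si](C)(C)C(C)(C)C)CO2 | intermediate
17 | (3R)-3-{2-[(tert-butyldimethylsilyl)oxy]-4-methoxy-3-(3-methylbut-2-en-1-yl)phenyl}-5-methoxy-7-[(triisopropylsilyl)oxy]-3,4-dihydro-2H-chromene | COc1cc(O[Si](C(C)C)(C(C)C)C(C)C)cc2c1C[C@H](c1ccc(OC)c(CC=C(C)C)c1O[Si](C)(C)C(C)(C)C)CO2 | intermediate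
18 | (3R)-3-[2-hydroxy-4-methoxy-3-(3-methylbut-2-en-1-yl)phenyl]-5-methoxy-3,4-dihydro-2H-chromen-7-ol | COc1cc(O)cc2c1C[C@H](c1ccc(OC)c(CC=C(C)C)c1O)CO2 | target

## Step count and risk

Total: 14 steps. Longest linear sequence: 13 steps (steps 1 to 6 and 8 to 14, from 1); the ring A branch adds step 7.

**Step 11 (key step, proposed new method).** The carbenoid may be diverted by attack of a methoxy oxygen followed by methyl transfer, or by carbene dimerisation. Face selection by the catalyst may be poor, and the product may enolise at C3 on handling. The fallback uses known chemistry, sets out from 13 and rejoins the route at 16: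
- Chelation-controlled removal of one methyl group ortho to the carbonyl with MgI2·OEt2 should give the 2-hydroxy-6-methoxy deoxybenzoin F1.
- Alpha-methylenation with paraformaldehyde and Et2NH in MeOH, followed by oxa-Michael closure, should give the racemic isoflavanone F2.
- Asymmetric transfer hydrogenation under dynamic kinetic resolution (RuCl(p-cymene)(TsDPEN) in the enantiomeric form matched to the (3R) series, HCO2H/Et3N) should give the cis epimer of 16, with C3 set by the ruthenium catalyst.

In this fallback C2 comes from formaldehyde and the insertion is given up.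

**Step 13.** Loss of the C3 proton from the C4 cation and reprotonation would erode the C3 configuration. Protonation of the prenyl alkene and reversible capture of the cation by the 2'-oxygen are the other hazards. The fallback avoids the cation altogether, sets out from 16 and rejoins at 17. NaN(SiMe3)2 is added at −78 °C to 16 and CS2 so that the alkoxide is trapped as it forms, and MeI then gives the O-alkyl S-methyl xanthate F3. Radical reduction with Bu3SnH and Et3B/air at room temperature should give 17 through a C4 radical that cannot affect C3.

**Step 12.** Enolisation at C3 before hydride delivery, on storage of 15 or through the aluminium alkoxide, would lower the enantiomeric purity. The fallback sets out from 15 and rejoins at 16. The reduction is run as an asymmetric transfer hydrogenation under equilibrating conditions (RuCl(p-cymene)(TsDPEN) matched to the (3R) series, HCO2H/Et3N), so that any epimerised material is funnelled back and the reduction catalyst, not the substrate, fixes C3. No new compound arises.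

**Step 8.** The hindered aryllithium may abstract a proton from the readily enolised arylacetaldehyde instead of adding, and the electron-rich carbinol may dehydrate on work-up. The fallback sets out from 8 and rejoins at 13, skipping step 9. Pinnick oxidation (NaClO2, NaH2PO4, excess 2-methylbut-2-ene) should give the arylacetic acid F4. Coupling with MeNHOMe·HCl (EDC, iPr2NEt) should give the Weinreb amide F5. Addition of 11 to this much weaker carbon acid should give ketone 13 directly.

**Step 10.** The amidine base may cleave or shift the 2'-silyl group, and the twisted aryl ketone may be deprotonated only slowly. The fallback sets out from 13 and rejoins at 14. LiN(SiMe3)2 and CF3CO2CH2CF3 at −78 °C should give the trifluoroacetylated ketone F6. Detrifluoroacetylative diazo transfer with MsN3, Et3N and water in MeCN should then give 14 without a strong amidine base.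

## Further compounds

F1 | step 11 | 2-{2-[(tert-butyldimethylsilyl)oxy]-4-methoxy-3-(3-methylbut-2-en-1-yl)phenyl}-1-{2-hydroxy-6-methoxy-4-[(triisopropylsilyl)oxy]phenyl}ethan-1-one | COc1cc(O[Si](C(C)C)(C(C)C)C(C)C)cc(O)c1C(=O)Cc1ccc(OC)c(CC=C(C)C)c1O[Si](C)(C)C(C)(C)C
F2 | step 11 | rac-3-{2-[(tert-butyldimethylsilyl)oxy]-4-methoxy-3-(3-methylbut-2-en-1-yl)phenyl}-5-methoxy-7-[(triisopropylsilyl)oxy]-2,3-dihydro-4H-chromen-4-one | COc1cc(O[Si](C(C)C)(C(C)C)C(C)C)cc2c1C(=O)C(c1ccc(OC)c(CC=C(C)C)c1O[Si](C)(C)C(C)(C)C)CO2
F3 | step 13 | O-[(3R)-3-{2-[(tert-butyldimethylsilyl)oxy]-4-methoxy-3-(3-methylbut-2-en-1-yl)phenyl}-5-methoxy-7-[(triisopropylsilyl)oxy]-3,4-dihydro-2H-chromen-4-yl] S-methyl carbonodithioate | COc1cc(O[Si](C(C)C)(C(C)C)C(C)C)cc2c1C(OC(=S)SC)[C@H](c1ccc(OC)c(CC=C(C)C)c1O[Si](C)(C)C(C)(C)C)CO2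
F0 | step 12 | none | none
F4 | step 8 | 2-{2-[(tert-butyldimethylsilyl)oxy]-4-methoxy-3-(3-methylbut-2-en-1-yl)phenyl}acetic acid | COc1ccc(CC(=O)O)c(O[Si](C)(C)C(C)(C)C)c1CC=C(C)C
F5 | step 8 | 2-{2-[(tert-butyldimethylsilyl)oxy]-4-methoxy-3-(3-methylbut-2-en-1-yl)phenyl}-N-methoxy-N-methylacetamide | COc1ccc(CC(=O)N(C)OC)c(O[Si](C)(C)C(C)(C)C)c1CC=C(C)C
F6 | step 10 | 2-{2-[(tert-butyldimethylsilyl)oxy]-4-methoxy-3-(3-methylbut-2-en-1-yl)phenyl}-1-{2,6-dimethoxy-4-[(triisopropylsilyl)oxy]phenyl}-4,4,4-trifluorobutane-1,3-dione | COc1cc(O[Si](C(C)C)(C(C)C)C(C)C)cc(OC)c1C(=O)C(C(=O)C(F)(F)F)c1ccc(OC)c(CC=C(C)C)c1O[Si](C)(C)C(C)(C)C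
A1 | alternative 1 | 3-methoxy-2-[(4-methylbenzenesulfonyl)methyl]-5-[(triisopropylsilyl)oxy]phenol | COc1cc(O[Si](C(C)C)(C(C)C)C(C)C)cc(O)c1CS(=O)(=O)c1ccc(C)cc1
A2 | alternative 1 | 2-[4-methoxy-2-(methoxymethoxy)-3-(3-methylbut-2-en-1-yl)phenyl]acetic acid | COCOc1c(CC(=O)O)ccc(OC)c1CC=C(C)C
A3 | alternative 1 | (3R)-5-methoxy-3-[4-methoxy-2-(methoxymethoxy)-3-(3-methylbut-2-en-1-yl)phenyl]-7-[(triisopropylsilyl)oxy]-3,4-dihydro-2H-chromen-2-one | COc1cc(O[Si](C(C)C)(C(C)C)C(C)C)cc2c1C[C@H](c1ccc(OC)c(CC=C(C)C)c1OCOC)C(=O)O2
A4 | alternative 2 | 4-methoxy-6-(methoxymethoxy)-1-benzofuran | COCOc1cc(OC)c2ccoc2c1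
A5 | alternative 2 | 3-{3-bromo-4-methoxy-2-[(triisopropylsilyl)oxy]phenyl}-3-chloro-3H-diazirine | COc1ccc(C2(Cl)N=N2)c(O[Si](C(C)C)(C(C)C)C(C)C)c1Br
A6 | alternative 2 | 3-{3-bromo-4-methoxy-2-[(triisopropylsilyl)oxy]phenyl}-5-methoxy-7-(methoxymethoxy)chromenylium chloride | COCOc1cc(OC)c2cc(-c3ccc(OC)c(Br)c3O[Si](C(C)C)(C(C)C)C(C)C)c[o+]c2c1.[Cl-]
A7 | alternative 3 | 2-{[2-bromo-6-methoxy-4-(methoxymethoxy)phenyl]methyl}-2-[4-methoxy-2-(methoxymethoxy)-3-(3-methylbut-2-en-1-yl)phenyl]propane-1,3-diol | COc1cc(OCOC)cc(Br)c1CC(CO)(CO)c1ccc(OC)c(CC=C(C)C)c1OCOC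
A8 | alternative 3 | {(3R)-5-methoxy-7-(methoxymethoxy)-3-[4-methoxy-2-(methoxymethoxy)-3-(3-methylbut-2-en-1-yl)phenyl]-3,4-dihydro-2H-chromen-3-yl}methanol | COc1cc(OCOC)cc2c1C[C@](CO)(c1ccc(OC)c(CC=C(C)C)c1OCOC)CO2
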